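**Retrosynthetic overview**
1. Target 28 ⇐ enone 26 / silyl enol ether 27 (C11 methyl by cuprate addition, then Saegusa–Ito oxidation) ⇐ triester 23 ⇐ triol 17 ⇐ cycloheptenone 15 (CBS reduction, then osmylation anti to the new carbinol).
2. 15 ⇐ seven-membered ketone 14 ⇐ one-carbon ring enlargement of the cyclohexanone ring of tricyclic ketone 7 through β-hydroxy selenide 13 (semipinacol shift that inserts the gem-dimethyl carbon).
3. 7 ⇐ cis-decalone epoxide 5 (cyclobutane by 4-exo enolate/epoxide closure) ⇐ (R)-Wieland–Miescher ketone 1; its methyl-bearing quaternary stereocentre is kept and its decalin skeleton is remodelled by C–C bond migration.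
4. Order of rings: both six-membered rings arrive with 1; the cyclobutane closes in step 5; the seven-membered ring arises in step 9 from the former enone ring of 1; the ring double bond is set last.
5. Enabling feature: in 7/13 the carbonyl (carbinol) carbon C8 of the six-membered ring C1–C6–C7–C8–C9–C10 lies between the CH2 group C9 and the more substituted, non-enolisable cyclobutane bridgehead C7. A cation on an exocyclic C(CH3)2 at C8 is therefore quenched by 1,2-shift of C7, and both C8 epimers converge.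

Key step: step 9

Remarks: (R)-Wieland–Miescher ketone is taken as a purchased starting material (it is also made from 2-methylcyclohexane-1,3-dione, methyl vinyl ketone and D-proline). Tricyclic compounds carry von Baeyer locants: tricyclo[4.4.0.0^{2,7}]decane for 6, 7 and 13, tricyclo[5.4.0.0^{2,8}]undecane from 14 on. The carbinol centre of 13 and C11 of 27 are destroyed in the next step; both epimers are used and the SMILES leave these centres open.

**Step 1**
Reactants: 1 (R)-Wieland–Miescher ketone
Product: 2 (4aR,5R)-5-hydroxy-4a-methyl-4,4a,5,6,7,8-hexahydronaphthalen-2(3H)-one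
Conditions: NaBH4 (0.3 equiv), EtOH, −10 °C
Reagents that add atoms: none
Why: Chemoselective borohydride reduction: the saturated ketone reacts faster than the enone carbonyl, and hydride adds anti to the angular methyl, so the hydroxyl (removed in step 3) is cis to it.

**Step 2**
Reactants: 2 (4aR,5R)-5-hydroxy-4a-methyl-4,4a,5,6,7,8-hexahydronaphthalen-2(3H)-one
Product: 3 (4aR,5R,8aS)-5-hydroxy-4a-methyloctahydronaphthalen-2(1H)-one (cis-fused)
Conditions: H2 (1 atm), 10% Pd/C, EtOH, rt
Reagents that add atoms: none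
Why: Heterogeneous catalytic hydrogenation of the octalone is expected to add hydrogen to C8a on the face of the angular methyl and so give the cis-fused decalone that the cyclobutane closure needs; any trans-fused isomer cannot cyclise and is removed.

**Step 3**
Reactants: 3 (4aR,5R,8aS)-5-hydroxy-4a-methyloctahydronaphthalen-2(1H)-one
Product: 4 (4aR,8aS)-4a-methyl-3,4,4a,7,8,8a-hexahydronaphthalen-2(1H)-one (cis-fused)
Conditions: Burgess reagent, benzene, 50 °C
Reagents that add atoms: none
Why: Burgess dehydration is a concerted syn-elimination (Ei) of the sulfamate ester that avoids a neopentyl cation; only C6 carries β-hydrogens, so only the C5=C6 alkene can form.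

**Step 4**
Reactants: 4 (4aR,8aS)-4a-methyl-3,4,4a,7,8,8a-hexahydronaphthalen-2(1H)-one
Product: 5 (4aR,5S,6R,8aS)-5,6-epoxy-4a-methyloctahydronaphthalen-2(1H)-one (oxirane syn to the angular methyl)
Conditions: mCPBA, NaHCO3, CH2Cl2, 0 °C
Reagents that add atoms: mCPBA O=C(OO)c1cccc(Cl)c1
Why: Prilezhaev epoxidation should occur on the convex face of the cis-decalin (the face of the angular methyl, away from the folded cyclohexanone ring) and faster than Baeyer–Villiger oxidation of the ketone; the oxygen on C5 is then anti to the carbon that must attack.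

**Step 5**
Reactants: 5 (4aR,5S,6R,8aS)-5,6-epoxy-4a-methyloctahydronaphthalen-2(1H)-one
Product: 6 3-hydroxy-1-methyltricyclo[4.4.0.0^{2,7}]decan-8-one (cyclobutane C1–C2–C7–C6; 3-OH turned toward C1)
Conditions: KOtBu (0.3 equiv), t-BuOH, 40 °C
Reagents that add atoms: none
Why: Intramolecular enolate alkylation by an epoxide (4-exo-tet): of the two equilibrating enolates only the one at C1 can reach C5; it attacks from the rear of the C5–O bond in preference to the 5-endo mode at C6 and closes the cyclobutane with inversion at C5, the cis ring fusion fixing the other centres.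

**Step 6**
Reactants: 6 3-hydroxy-1-methyltricyclo[4.4.0.0^{2,7}]decan-8-one
Product: 7 3-(tert-butyldimethylsilyloxy)-1-methyltricyclo[4.4.0.0^{2,7}]decan-8-one
Conditions: TBSCl, imidazole, DMF, rt
Reagents that add atoms: tert-butyldimethylsilyl chloride CC(C)(C)[Si](C)(C)Cl
Why: Standard silylation protects the secondary carbinol against the organolithium, Lewis acid and oxidants that follow.

**Step 7**
Reactants: 8 acetone; 9 dimethyl diselenide
Product: 11 2,2-bis(methylselanyl)propane, via methaneselenol 10 (not isolated)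
Conditions: 9, H3PO2 (50% aq.), THF, 40 °C; then 8, ZnCl2 (cat.), CH2Cl2, 0 °C → rt
Reagents that add atoms: none
Why: Hypophosphorous acid reduces the diselenide to the selenol, which forms the selenoacetal of acetone under Lewis acid catalysis (selenoacetalisation).

**Step 8**
Reactants: 7 3-(tert-butyldimethylsilyloxy)-1-methyltricyclo[4.4.0.0^{2,7}]decan-8-one; 11 2,2-bis(methylselanyl)propane
Product: 13 3-(tert-butyldimethylsilyloxy)-1-methyl-8-[2-(methylselanyl)propan-2-yl]tricyclo[4.4.0.0^{2,7}]decan-8-ol (both C8 epimers), via 2-lithio-2-(methylselanyl)propane 12 (not isolated)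
Conditions: 11, n-BuLi, THF, −78 °C; then 7, −78 °C; aq. NH4Cl
Reagents that add atoms: none
Why: Selenium–lithium exchange gives the α-selanyl tertiary organolithium, which adds 1,2 to the ketone (enolisation toward the only enolisable CH2 is slow at −78 °C); the carbinol configuration does not matter.

**Step 9**
Reactants: 13 3-(tert-butyldimethylsilyloxy)-1-methyl-8-[2-(methylselanyl)propan-2-yl]tricyclo[4.4.0.0^{2,7}]decan-8-ol
Product: 14 9-(tert-butyldimethylsilyloxy)-2,6,6-trimethyltricyclo[5.4.0.0^{2,8}]undecan-5-one (cyclobutane C1–C2–C8–C7)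
Conditions: AgBF4, neutral Al2O3, CH2Cl2, 20 °C
Reagents that add atoms: none
Why: Silver(I) binds the selenium of 13 and C–Se heterolysis leaves a tertiary carbocation on the exocyclic C(CH3)2 carbon next to the carbinol carbon; the hydroxyl lone pair then drives a 1,2-shift (semipinacol, Tiffeneau–Demjanov type) of the cyclobutane bridgehead carbon C7 from C8 to the cationic carbon, which cleaves the C7–C8 bond of the cyclohexane ring inherited from the Wieland–Miescher ketone and releases ketone 14. The closest known reaction type is the silver- or thallium-promoted ring enlargement of β-hydroxyalkyl selenides made from cyclohexanones and 2-lithio-2-(methylselanyl)propane, which gives 2,2-dimethylcycloheptanones. No ring is closed from an open chain: the six-membered ring C1–C6–C7–C8–C9–C10 of 13 becomes the seven-membered ring C1–C2–C3–C4–C5–C6–C7 of 14 by insertion of the new quaternary C6 between the old C8 and C7, while the cyclobutane and the second six-membered ring are untouched. No stereocentre is created (C6 carries two methyl groups), the migrating C7 keeps its configuration, and the carbinol centre disappears, so both epimers of 13 converge on one product. The step needs migration of the bridgehead CH in preference to the CH2 group C9, and 1,2-shift in preference to oxirane formation or proton loss: the more substituted, more electron-rich ring carbon is the better migrating group (as in Baeyer–Villiger oxidation of bicyclo[3.1.1]heptan-2-ones), the cation is generated only at the selenium-bearing carbon and never next to the cyclobutane, and alumina buffers the HBF4 so that the silyl ether survives.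

**Step 10**
Reactants: 14 9-(tert-butyldimethylsilyloxy)-2,6,6-trimethyltricyclo[5.4.0.0^{2,8}]undecan-5-one
Product: 15 9-(tert-butyldimethylsilyloxy)-2,6,6-trimethyltricyclo[5.4.0.0^{2,8}]undec-3-en-5-one
Conditions: IBX, DMSO, 70 °C
Reagents that add atoms: none
Why: IBX dehydrogenation of a ketone to the enone; the gem-dimethyl carbon blocks one side, so only the C3=C4 double bond can form.

**Step 11**
Reactants: 15 9-(tert-butyldimethylsilyloxy)-2,6,6-trimethyltricyclo[5.4.0.0^{2,8}]undec-3-en-5-one
Product: 16 (5R)-9-(tert-butyldimethylsilyloxy)-2,6,6-trimethyltricyclo[5.4.0.0^{2,8}]undec-3-en-5-ol (5-OH turned toward C1)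
Conditions: (S)-2-methyl-CBS-oxazaborolidine (20 mol %), catecholborane, toluene, −78 °C
Reagents that add atoms: none
Why: Corey–Bakshi–Shibata reduction gives reagent-controlled 1,2-reduction; with the quaternary C6 as the large group the (S)-catalyst should deliver hydride to the face that gives the (5R)-alcohol, since the substrate itself barely differentiates the enone faces.

**Step 12**
Reactants: 16 (5R)-9-(tert-butyldimethylsilyloxy)-2,6,6-trimethyltricyclo[5.4.0.0^{2,8}]undec-3-en-5-ol
Product: 17 9-(tert-butyldimethylsilyloxy)-2,6,6-trimethyltricyclo[5.4.0.0^{2,8}]undecane-3,4,5-triol (3,4-cis and turned toward C8; 4,5-trans)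
Conditions: OsO4 (5 mol %), NMO, acetone–H2O, rt
Reagents that add atoms: N-methylmorpholine N-oxide C[N+]1([O-])CCOCC1; water O
Why: Upjohn dihydroxylation of the cis-alkene should occur anti to the allylic hydroxyl (the usual sense for osmylation of cyclic allylic alcohols), giving the 3,4-cis-diol trans to the 5-OH.

**Step 13**
Reactants: 17 9-(tert-butyldimethylsilyloxy)-2,6,6-trimethyltricyclo[5.4.0.0^{2,8}]undecane-3,4,5-triol
Product: 18 9-(tert-butyldimethylsilyloxy)-2,6,6-trimethyl-4-(triethylsilyloxy)tricyclo[5.4.0.0^{2,8}]undecane-3,5-diol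
Conditions: TESCl (1.05 equiv), imidazole, CH2Cl2, −40 °C
Reagents that add atoms: chlorotriethylsilane CC[Si](Cl)(CC)CC
Why: Silylation under kinetic control selects the C4 hydroxyl, the only one of the three with no quaternary carbon next to it.

**Step 14**
Reactants: 18 9-(tert-butyldimethylsilyloxy)-2,6,6-trimethyl-4-(triethylsilyloxy)tricyclo[5.4.0.0^{2,8}]undecane-3,5-diol; 19 angelic acid (2 equiv)
Product: 21 3,5-bis(angelate) of 18, via angelic 2,4,6-trichlorobenzoic anhydride 20 (not isolated)
Conditions: 19, 2,4,6-trichlorobenzoyl chloride, Et3N, toluene, rt; then 18, 80 °C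
Reagents that add atoms: none
Why: Yamaguchi-type esterification through the mixed anhydride, run without DMAP, acylates hindered secondary alcohols while keeping the Z geometry of the angelate; the silyl ether at C4 cannot migrate as an acetate would.

**Step 15**
Reactants: 21 3,5-bis(angelate) of 18
Product: 22 9-(tert-butyldimethylsilyloxy)-4-hydroxy-2,6,6-trimethyltricyclo[5.4.0.0^{2,8}]undecane-3,5-diyl bis[(Z)-2-methylbut-2-enoate]
Conditions: PPTS, MeOH, 0 °C
Reagents that add atoms: none
Why: Acid-catalysed methanolysis removes the triethylsilyl ether much faster than the tert-butyldimethylsilyl ether and leaves the esters intact.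

**Step 16**
Reactants: 22 9-(tert-butyldimethylsilyloxy)-4-hydroxy-2,6,6-trimethyltricyclo[5.4.0.0^{2,8}]undecane-3,5-diyl bis[(Z)-2-methylbut-2-enoate]
Product: 23 4-acetoxy-9-(tert-butyldimethylsilyloxy)-2,6,6-trimethyltricyclo[5.4.0.0^{2,8}]undecane-3,5-diyl bis[(Z)-2-methylbut-2-enoate]
Conditions: Ac2O, pyridine, DMAP (cat.), CH2Cl2, rt
Reagents that add atoms: acetic anhydride CC(=O)OC(C)=O
Why: DMAP-catalysed acetylation of the last free hydroxyl; as no free vicinal hydroxyl remains, acyl migration cannot scramble the ester pattern.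

**Step 17**
Reactants: 23 4-acetoxy-9-(tert-butyldimethylsilyloxy)-2,6,6-trimethyltricyclo[5.4.0.0^{2,8}]undecane-3,5-diyl bis[(Z)-2-methylbut-2-enoate]
Product: 24 4-acetoxy-9-hydroxy-2,6,6-trimethyltricyclo[5.4.0.0^{2,8}]undecane-3,5-diyl bis[(Z)-2-methylbut-2-enoate]
Conditions: HF·pyridine, pyridine, THF, 0 °C → rt
Reagents that add atoms: none
Why: Fluoride-mediated desilylation with buffered HF·pyridine frees the C9 carbinol without transesterification.

**Step 18**
Reactants: 24 4-acetoxy-9-hydroxy-2,6,6-trimethyltricyclo[5.4.0.0^{2,8}]undecane-3,5-diyl bis[(Z)-2-methylbut-2-enoate]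
Product: 26 4-acetoxy-2,6,6-trimethyl-9-oxotricyclo[5.4.0.0^{2,8}]undec-10-ene-3,5-diyl bis[(Z)-2-methylbut-2-enoate], via 9-ketone 25 (not isolated)
Conditions: IBX (4 equiv), DMSO, 75 °C
Reagents that add atoms: none
Why: IBX oxidises the alcohol to the ketone and then dehydrogenates it; C8 is a cyclobutane bridgehead and cannot enolise, so only the C10=C11 double bond forms.

**Step 19**
Reactants: 26 4-acetoxy-2,6,6-trimethyl-9-oxotricyclo[5.4.0.0^{2,8}]undec-10-ene-3,5-diyl bis[(Z)-2-methylbut-2-enoate]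
Product: 27 4-acetoxy-2,6,6,11-tetramethyl-9-(trimethylsilyloxy)tricyclo[5.4.0.0^{2,8}]undec-9-ene-3,5-diyl bis[(Z)-2-methylbut-2-enoate] (C11 epimers)
Conditions: Me2CuLi (from CuI, MeLi), TMSCl, THF, −78 °C
Reagents that add atoms: methyllithium (as lithium dimethylcuprate) [Li]C; chlorotrimethylsilane C[Si](C)(C)Cl
Why: Chlorotrimethylsilane-accelerated conjugate addition of lithium dimethylcuprate to the unhindered cis-enone should be far faster than any reaction with the acetate or the trisubstituted angelates; the enolate is trapped as the silyl enol ether and the C11 configuration does not matter.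

**Step 20**
Reactants: 27 4-acetoxy-2,6,6,11-tetramethyl-9-(trimethylsilyloxy)tricyclo[5.4.0.0^{2,8}]undec-9-ene-3,5-diyl bis[(Z)-2-methylbut-2-enoate]
Product: 28 (1R,2R,3S,4R,5S,7S,8R)-4-acetoxy-2,6,6,11-tetramethyl-9-oxotricyclo[5.4.0.0^{2,8}]undec-10-ene-3,5-diyl bis[(Z)-2-methylbut-2-enoate] (target, CNP0335415.1)
Conditions: Pd(OAc)2 (1.05 equiv), MeCN, rt
Reagents that add atoms: none
Why: Saegusa–Ito oxidation: the palladium(II) enolate undergoes β-hydride elimination of the C11 hydrogen and gives the β-methyl enone.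

**Compound list**
1 | (R)-Wieland–Miescher ketone, (8aR)-8a-methyl-3,4,8,8a-tetrahydronaphthalene-1,6(2H,7H)-dione | C[C@@]12CCC(=O)C=C1CCCC2=O | starting material
2 | (4aR,5R)-5-hydroxy-4a-methyl-4,4a,5,6,7,8-hexahydronaphthalen-2(3H)-one | C[C@@]12CCC(=O)C=C1CCC[C@H]2O | intermediate
3 | (4aR,5R,8aS)-5-hydroxy-4a-methyloctahydronaphthalen-2(1H)-one, cis-fused | C[C@@]12CCC(=O)C[C@@H]1CCC[C@H]2O | intermediate
4 | (4aR,8aS)-4a-methyl-3,4,4a,7,8,8a-hexahydronaphthalen-2(1H)-one, cis-fused | C[C@@]12CCC(=O)C[C@@H]1CCC=C2 | intermediate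
5 | (4aR,5S,6R,8aS)-5,6-epoxy-4a-methyloctahydronaphthalen-2(1H)-one, oxirane syn to the angular methyl | C[C@@]12CCC(=O)C[C@@H]1CC[C@H]3O[C@@H]23 | intermediate
6 | 3-hydroxy-1-methyltricyclo[4.4.0.0^{2,7}]decan-8-one, 3-OH turned toward C1 | O=C1CC[C@@]2(C)[C@@H]3[C@H](O)CC[C@H]2[C@@H]31 | intermediate
7 | 3-(tert-butyldimethylsilyloxy)-1-methyltricyclo[4.4.0.0^{2,7}]decan-8-one | O=C1CC[C@@]2(C)[C@@H]3[C@H](O[Si](C)(C)C(C)(C)C)CC[C@H]2[C@@H]31 | intermediate
8 | acetone | CC(C)=O | starting material
9 | dimethyl diselenide | C[Se][Se]C | starting material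
10 | methaneselenol | C[SeH] | intermediate (not isolated)
11 | 2,2-bis(methylselanyl)propane | CC(C)([Se]C)[Se]C | intermediate
12 | 2-lithio-2-(methylselanyl)propane | [Li]C(C)(C)[Se]C | intermediate (not isolated)
13 | 3-(tert-butyldimethylsilyloxy)-1-methyl-8-[2-(methylselanyl)propan-2-yl]tricyclo[4.4.0.0^{2,7}]decan-8-ol, both C8 epimers | C[Se]C(C)(C)C1(O)CC[C@@]2(C)[C@@H]3[C@H](O[Si](C)(C)C(C)(C)C)CC[C@H]2[C@@H]31 | intermediate
14 | 9-(tert-butyldimethylsilyloxy)-2,6,6-trimethyltricyclo[5.4.0.0^{2,8}]undecan-5-one | O=C1CC[C@@]2(C)[C@@H]3[C@H](O[Si](C)(C)C(C)(C)C)CC[C@H]2[C@@H]3C1(C)C | intermediate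
15 | 9-(tert-butyldimethylsilyloxy)-2,6,6-trimethyltricyclo[5.4.0.0^{2,8}]undec-3-en-5-one | O=C1C=C[C@@]2(C)[C@@H]3[C@H](O[Si](C)(C)C(C)(C)C)CC[C@H]2[C@@H]3C1(C)C | intermediate
16 | (5R)-9-(tert-butyldimethylsilyloxy)-2,6,6-trimethyltricyclo[5.4.0.0^{2,8}]undec-3-en-5-ol | O[C@@H]1C=C[C@@]2(C)[C@@H]3[C@H](O[Si](C)(C)C(C)(C)C)CC[C@H]2[C@@H]3C1(C)C | intermediate
17 | 9-(tert-butyldimethylsilyloxy)-2,6,6-trimethyltricyclo[5.4.0.0^{2,8}]undecane-3,4,5-triol (3,4-cis, 4,5-trans) | O[C@@H]1[C@@H](O)[C@@H](O)[C@@]2(C)[C@@H]3[C@H](O[Si](C)(C)C(C)(C)C)CC[C@H]2[C@@H]3C1(C)C | intermediate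
18 | 9-(tert-butyldimethylsilyloxy)-2,6,6-trimethyl-4-(triethylsilyloxy)tricyclo[5.4.0.0^{2,8}]undecane-3,5-diol | O[C@@H]1[C@@H](O[Si](CC)(CC)CC)[C@@H](O)[C@@]2(C)[C@@H]3[C@H](O[Si](C)(C)C(C)(C)C)CC[C@H]2[C@@H]3C1(C)C | intermediate
19 | angelic acid, (Z)-2-methylbut-2-enoic acid | C/C=C(/C)C(=O)O | starting material
20 | angelic 2,4,6-trichlorobenzoic anhydride | C/C=C(/C)C(=O)OC(=O)c1c(Cl)cc(Cl)cc1Cl | intermediate (not isolated)
21 | 9-(tert-butyldimethylsilyloxy)-2,6,6-trimethyl-4-(triethylsilyloxy)tricyclo[5.4.0.0^{2,8}]undecane-3,5-diyl bis[(Z)-2-methylbut-2-enoate] | C/C=C(/C)C(=O)O[C@@H]1[C@@H](O[Si](CC)(CC)CC)[C@@H](OC(=O)/C(C)=C\C)[C@@]2(C)[C@@H]3[C@H](O[Si](C)(C)C(C)(C)C)CC[C@H]2[C@@H]3C1(C)C | intermediate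
22 | 9-(tert-butyldimethylsilyloxy)-4-hydroxy-2,6,6-trimethyltricyclo[5.4.0.0^{2,8}]undecane-3,5-diyl bis[(Z)-2-methylbut-2-enoate] | C/C=C(/C)C(=O)O[C@@H]1[C@@H](O)[C@@H](OC(=O)/C(C)=C\C)[C@@]2(C)[C@@H]3[C@H](O[Si](C)(C)C(C)(C)C)CC[C@H]2[C@@H]3C1(C)C | intermediate
23 | 4-acetoxy-9-(tert-butyldimethylsilyloxy)-2,6,6-trimethyltricyclo[5.4.0.0^{2,8}]undecane-3,5-diyl bis[(Z)-2-methylbut-2-enoate] | C/C=C(/C)C(=O)O[C@@H]1[C@@H](OC(C)=O)[C@@H](OC(=O)/C(C)=C\C)[C@@]2(C)[C@@H]3[C@H](O[Si](C)(C)C(C)(C)C)CC[C@H]2[C@@H]3C1(C)C | intermediate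
24 | 4-acetoxy-9-hydroxy-2,6,6-trimethyltricyclo[5.4.0.0^{2,8}]undecane-3,5-diyl bis[(Z)-2-methylbut-2-enoate] | C/C=C(/C)C(=O)O[C@@H]1[C@@H](OC(C)=O)[C@@H](OC(=O)/C(C)=C\C)[C@@]2(C)[C@@H]3[C@H](O)CC[C@H]2[C@@H]3C1(C)C | intermediate
25 | 4-acetoxy-2,6,6-trimethyl-9-oxotricyclo[5.4.0.0^{2,8}]undecane-3,5-diyl bis[(Z)-2-methylbut-2-enoate] | C/C=C(/C)C(=O)O[C@@H]1[C@@H](OC(C)=O)[C@@H](OC(=O)/C(C)=C\C)[C@@]2(C)[C@@H]3C(=O)CC[C@H]2[C@@H]3C1(C)C | intermediate (not isolated)
26 | 4-acetoxy-2,6,6-trimethyl-9-oxotricyclo[5.4.0.0^{2,8}]undec-10-ene-3,5-diyl bis[(Z)-2-methylbut-2-enoate] | C/C=C(/C)C(=O)O[C@@H]1[C@@H](OC(C)=O)[C@@H](OC(=O)/C(C)=C\C)[C@@]2(C)[C@@H]3C(=O)C=C[C@H]2[C@@H]3C1(C)C | intermediate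
27 | 4-acetoxy-2,6,6,11-tetramethyl-9-(trimethylsilyloxy)tricyclo[5.4.0.0^{2,8}]undec-9-ene-3,5-diyl bis[(Z)-2-methylbut-2-enoate], C11 epimers | C/C=C(/C)C(=O)O[C@@H]1[C@@H](OC(C)=O)[C@@H](OC(=O)/C(C)=C\C)[C@@]2(C)[C@@H]3C(O[Si](C)(C)C)=CC(C)[C@H]2[C@@H]3C1(C)C | intermediate
28 | (1R,2R,3S,4R,5S,7S,8R)-4-acetoxy-2,6,6,11-tetramethyl-9-oxotricyclo[5.4.0.0^{2,8}]undec-10-ene-3,5-diyl bis[(Z)-2-methylbut-2-enoate] | C/C=C(/C)C(=O)O[C@@H]1[C@@H](OC(C)=O)[C@@H](OC(=O)/C(C)=C\C)[C@@]2(C)[C@@H]3C(=O)C=C(C)[C@H]2[C@@H]3C1(C)C | target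

**Step count and risks**
Total step count: 20. Longest linear sequence: 19 steps (steps 1–6 and 8–20; step 7 makes the selenoacetal).

Steps most likely to fail:

1. Step 9 (ring enlargement). The tertiary cation may be trapped by the neighbouring hydroxyl to give an oxirane or may lose a proton to give the isopropenyl carbinol, and the CH2 carbon may migrate in competition with the bridgehead carbon. Fallback, an anionic instead of a cationic 1,2-shift, setting out from 7 and returning at 14: addition of 1,1-dibromoethyllithium (1,1-dibromoethane, LDA, THF, −95 °C) to 7 should give the dibromo carbinol F1. Two equivalents of n-butyllithium then form the β-oxido carbenoid, whose pinacol-type shift to the electron-poor carbenoid carbon (expected again to favour the more substituted bridgehead carbon, with no free cation, acid or selenium) gives the lithium enolate of the 6-methyl cycloheptanone F2. C-methylation of this enolate with iodomethane (THF–HMPA), at the carbon that already bears the methyl group, gives 14.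

2. Step 5 (cyclobutane closure). The base may isomerise the epoxide to an allylic alcohol, the enolate oxygen may alkylate, or opening at the carbon next to the quaternary centre may be too slow. Fallback, a cyclic sulfate as a stronger and irreversible electrophile, setting out from 4 and returning at 6: osmium tetroxide/NMO dihydroxylation of 4 on the same convex face gives the cis-diol F3, and sulfuryl chloride/triethylamine converts it into the cyclic sulfate F4. Potassium tert-butoxide in THF closes the cyclobutane at the carbon next to the quaternary centre and leaves the potassium sulfate monoester F5, and hydrolysis with aqueous sulfuric acid in THF gives 6.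

3. Step 14 (double angeloylation). Acylation of two carbinols that each adjoin a quaternary carbon may stall, and forcing conditions may isomerise the angelate to the tiglate. Fallback, making the Z double bonds after the acylation, setting out from 18 and returning at 21: acylation of 18 with 2-[bis(2,2,2-trifluoroethoxy)phosphoryl]propanoyl chloride (pyridine, DMAP, CH2Cl2) gives the bis(phosphonopropanoate) F6. Still–Gennari olefination of F6 with acetaldehyde (KHMDS, 18-crown-6, THF, −78 °C) sets both trisubstituted Z double bonds under kinetic control and gives 21.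

**Further compounds**
F1 | step 9 | 3-(tert-butyldimethylsilyloxy)-8-(1,1-dibromoethyl)-1-methyltricyclo[4.4.0.0^{2,7}]decan-8-ol | CC(Br)(Br)C1(O)CC[C@@]2(C)[C@@H]3[C@H](O[Si](C)(C)C(C)(C)C)CC[C@H]2[C@@H]31
F2 | step 9 | lithium 9-(tert-butyldimethylsilyloxy)-2,6-dimethyltricyclo[5.4.0.0^{2,8}]undec-5-en-5-olate | [Li]OC=1CC[C@@]2(C)[C@@H]3[C@H](O[Si](C)(C)C(C)(C)C)CC[C@H]2[C@@H]3C=1C
F3 | step 5 | cis-5,6-dihydroxy-4a-methyloctahydronaphthalen-2(1H)-one, diol syn to the angular methyl | C[C@@]12CCC(=O)C[C@@H]1CC[C@@H](O)[C@H]2O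
F4 | step 5 | 5,6-cyclic sulfate of F3 | C[C@@]12CCC(=O)C[C@@H]1CC[C@H]3OS(=O)(=O)O[C@@H]23
F5 | step 5 | potassium 1-methyl-8-oxotricyclo[4.4.0.0^{2,7}]decan-3-yl sulfate | O=C1CC[C@@]2(C)[C@@H]3[C@H](OS(=O)(=O)[O-])CC[C@H]2[C@@H]31.[K+]
F6 | step 14 | 9-(tert-butyldimethylsilyloxy)-2,6,6-trimethyl-4-(triethylsilyloxy)tricyclo[5.4.0.0^{2,8}]undecane-3,5-diyl bis{2-[bis(2,2,2-trifluoroethoxy)phosphoryl]propanoate} | CC(C(=O)O[C@@H]1[C@@H](O[Si](CC)(CC)CC)[C@@H](OC(=O)C(C)P(=O)(OCC(F)(F)F)OCC(F)(F)F)[C@@]2(C)[C@@H]3[C@H](O[Si](C)(C)C(C)(C)C)CC[C@H]2[C@@H]3C1(C)C)P(=O)(OCC(F)(F)F)OCC(F)(F)F
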